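**Retrosynthetic overview**
- The target is unmasked last from its 5-O-methyl, 4'-O-benzyl ether: chelation-controlled 5-O-demethylation, then hydrogenolysis of the benzyl ether.
- Ring C (the pyranone) is the only ring built, and it is built last, by oxidative cyclisation of a 2'-hydroxychalcone whose single free OH fixes the 5,7,8-oxygenation pattern.
- Key C–C disconnection: the chalcone Cα–Cβ bond, made by an intermolecular Claisen–Schmidt aldol condensation between a ring A acetophenone and a ring B benzaldehyde.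
- Ring A fragment: 2-hydroxy-3,4,6-trimethoxyacetophenone from 3,4,5-trimethoxyphenol (O-methylation, then Friedel–Crafts acetylation with ortho-demethylation).
- Ring B fragment: 4-benzyloxy-2,3-dimethoxybenzaldehyde from 2,3,4-trihydroxybenzaldehyde (selective 4-O-benzylation, then methylation); both benzene rings are bought in.

Assumption: the target has no stereocentre and is achiral, so the structure drawn is its only stereoisomer; the (E)-alkene of the chalcone and two racemic, transient sp3 centres are erased before the end.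

**Route**

Step 1
Reactants: 1 3,4,5-trimethoxyphenol
Product: 2 1,2,3,5-tetramethoxybenzene
Conditions: MeI (1.5 equiv), K2CO3 (2 equiv), acetone, reflux, 12 h
Reagents that add atoms: iodomethane, CI
Why: Williamson O-methylation of the only phenol gives the symmetrical tetramethyl ether, so no regiochemical question arises.

Step 2
Reactants: 2 1,2,3,5-tetramethoxybenzene
Product: 4 1-(2-hydroxy-3,4,6-trimethoxyphenyl)ethanone, via 2,3,4,6-tetramethoxyacetophenone 3 (not isolated)
Conditions: AcCl (1.2 equiv), AlCl3 (2.5 equiv), Et2O, 0 °C → rt, 24 h; then ice/2 M HCl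
Reagents that add atoms: acetyl chloride, CC(Cl)=O
Why: Friedel–Crafts acylation can only occur at the two equivalent free positions, and the AlCl3-complexed ketone then cleaves the more crowded ortho-methoxy group (the one buttressed by a neighbouring OMe) by chelation-assisted demethylation, leaving the phenol that becomes the ring C oxygen.

Step 3
Reactants: 5 2,3,4-trihydroxybenzaldehyde
Product: 6 4-(benzyloxy)-2,3-dihydroxybenzaldehyde
Conditions: BnBr (1.05 equiv), NaHCO3 (1.2 equiv), KI (0.1 equiv), DMF, 40 °C, 20 h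
Reagents that add atoms: benzyl bromide, BrCc1ccccc1
Why: Williamson etherification under weak-base control, in which only the most acidic 4-OH (para to the formyl group) is ionised, the 2-OH being hydrogen-bonded to the aldehyde and the 3-OH being the least acidic.

Step 4
Reactants: 6 4-(benzyloxy)-2,3-dihydroxybenzaldehyde
Product: 7 4-(benzyloxy)-2,3-dimethoxybenzaldehyde
Conditions: MeI (3 equiv), K2CO3 (3 equiv), DMF, rt → 40 °C, 12 h
Reagents that add atoms: iodomethane, CI
Why: Exhaustive Williamson O-methylation of the two remaining phenols; the benzyl ether and the non-enolisable aldehyde are inert to K2CO3/MeI.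

Step 5
Reactants: 4 1-(2-hydroxy-3,4,6-trimethoxyphenyl)ethanone; 7 4-(benzyloxy)-2,3-dimethoxybenzaldehyde
Product: 9 (E)-3-[4-(benzyloxy)-2,3-dimethoxyphenyl]-1-(2-hydroxy-3,4,6-trimethoxyphenyl)prop-2-en-1-one, via racemic aldol adduct 8 (not isolated)
Conditions: KOH (50% aq., excess), EtOH, rt, 48 h; then 2 M HCl to pH 3
Reagents that add atoms: none
Why: Claisen–Schmidt (crossed aldol) condensation, in which the methyl ketone enolate of 4 adds to the non-enolisable aldehyde 7 to forge the Cα–Cβ bond joining the two fragments, and E1cB loss of water from the racemic adduct gives the thermodynamically favoured (E)-enone with no stereocentre left.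

Step 6
Reactants: 9 (E)-3-[4-(benzyloxy)-2,3-dimethoxyphenyl]-1-(2-hydroxy-3,4,6-trimethoxyphenyl)prop-2-en-1-one
Product: 11 2-[4-(benzyloxy)-2,3-dimethoxyphenyl]-5,7,8-trimethoxy-4H-chromen-4-one, via racemic flavanone 10 (not isolated)
Conditions: I2 (10 mol %), DMSO, 130 °C, 3 h; then aq. Na2S2O3 wash
Reagents that add atoms: none
Why: Iodine-catalysed oxidative cyclisation of a 2'-hydroxychalcone, in which 6-endo oxa-Michael addition of the only free phenol closes ring C as the flavanone and α-iodination/HI elimination dehydrogenates it while DMSO reoxidises HI to I2.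

Step 7
Reactants: 11 2-[4-(benzyloxy)-2,3-dimethoxyphenyl]-5,7,8-trimethoxy-4H-chromen-4-one
Product: 12 2-[4-(benzyloxy)-2,3-dimethoxyphenyl]-5-hydroxy-7,8-dimethoxy-4H-chromen-4-one
Conditions: BCl3 (1.0 M in CH2Cl2, 1.5 equiv), CH2Cl2, −78 °C → 0 °C, 2 h; then ice/1 M HCl
Reagents that add atoms: none
Why: Chelation-controlled demethylation, in which BCl3 binds the pyranone carbonyl and cleaves only the peri 5-OMe through a six-membered boron chelate, the limited charge and low temperature sparing the benzyl ether and the other four methoxy groups.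

Step 8
Reactants: 12 2-[4-(benzyloxy)-2,3-dimethoxyphenyl]-5-hydroxy-7,8-dimethoxy-4H-chromen-4-one
Product: 13 5,4'-dihydroxy-7,8,2',3'-tetramethoxyflavone
Conditions: H2 (1 atm), 10% Pd/C, EtOAc–THF (1:1), rt, 3 h
Reagents that add atoms: none
Why: Catalytic hydrogenolysis of the benzyl aryl ether frees the 4'-phenol under neutral conditions that leave the aromatic pyranone and the methyl ethers untouched.

**Compound list**
1 | 3,4,5-trimethoxyphenol | COc1cc(O)cc(OC)c1OC | starting material
2 | 1,2,3,5-tetramethoxybenzene | COc1cc(OC)c(OC)c(OC)c1 | intermediate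
3 | 2,3,4,6-tetramethoxyacetophenone, 1-(2,3,4,6-tetramethoxyphenyl)ethanone | CC(=O)c1c(OC)cc(OC)c(OC)c1OC | intermediate
4 | 1-(2-hydroxy-3,4,6-trimethoxyphenyl)ethanone | CC(=O)c1c(OC)cc(OC)c(OC)c1O | intermediate
5 | 2,3,4-trihydroxybenzaldehyde | O=Cc1ccc(O)c(O)c1O | starting material
6 | 4-(benzyloxy)-2,3-dihydroxybenzaldehyde | O=Cc1ccc(OCc2ccccc2)c(O)c1O | intermediate
7 | 4-(benzyloxy)-2,3-dimethoxybenzaldehyde | COc1c(C=O)ccc(OCc2ccccc2)c1OC | intermediate
8 | racemic aldol adduct, rac-3-[4-(benzyloxy)-2,3-dimethoxyphenyl]-3-hydroxy-1-(2-hydroxy-3,4,6-trimethoxyphenyl)propan-1-one | COc1cc(OC)c(C(=O)CC(O)c2ccc(OCc3ccccc3)c(OC)c2OC)c(O)c1OC | intermediate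
9 | (E)-3-[4-(benzyloxy)-2,3-dimethoxyphenyl]-1-(2-hydroxy-3,4,6-trimethoxyphenyl)prop-2-en-1-one | COc1cc(OC)c(C(=O)/C=C/c2ccc(OCc3ccccc3)c(OC)c2OC)c(O)c1OC | intermediate
10 | racemic flavanone, rac-2-[4-(benzyloxy)-2,3-dimethoxyphenyl]-5,7,8-trimethoxychroman-4-one | COc1cc(OC)c2c(c1OC)OC(c1ccc(OCc3ccccc3)c(OC)c1OC)CC2=O | intermediate
11 | 2-[4-(benzyloxy)-2,3-dimethoxyphenyl]-5,7,8-trimethoxy-4H-chromen-4-one | COc1cc(OC)c2c(=O)cc(-c3ccc(OCc4ccccc4)c(OC)c3OC)oc2c1OC | intermediate
12 | 2-[4-(benzyloxy)-2,3-dimethoxyphenyl]-5-hydroxy-7,8-dimethoxy-4H-chromen-4-one | COc1cc(O)c2c(=O)cc(-c3ccc(OCc4ccccc4)c(OC)c3OC)oc2c1OC | intermediate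
13 | 5,4'-dihydroxy-7,8,2',3'-tetramethoxyflavone, 5-hydroxy-2-(4-hydroxy-2,3-dimethoxyphenyl)-7,8-dimethoxy-4H-chromen-4-one | COc1cc(O)c2c(=O)cc(-c3ccc(O)c(OC)c3OC)oc2c1OC | target

**Count**
Total steps: 8. Longest linear sequence: 6 steps (steps 1, 2, 5, 6, 7, 8, or equally steps 3, 4, 5, 6, 7, 8).

**Three steps most likely to fail**

(a) Step 3, mono-benzylation of one of three phenols. The risk is over-alkylation at O-3 or incomplete conversion. The fallback sets out from 5 and separates the oxygens with a ketal.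
- Heating 5 with dichlorodiphenylmethane (Ph2CCl2, diphenyl ether, 175 °C) ties O-3 and O-4 together and leaves the chelated 2-OH free, giving 4-hydroxy-2,2-diphenyl-1,3-benzodioxole-5-carbaldehyde F1.
- MeI/K2CO3 in DMF methylates that OH to 4-methoxy-2,2-diphenyl-1,3-benzodioxole-5-carbaldehyde F2.
- AcOH–H2O (4:1) at reflux removes the ketal to give 3,4-dihydroxy-2-methoxybenzaldehyde F3.
- With only two phenols left, BnBr/NaHCO3/KI in DMF at 40 °C alkylates the para-OH, as is usual for protocatechualdehyde-type substrates, giving 4-(benzyloxy)-3-hydroxy-2-methoxybenzaldehyde F4.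
- MeI/K2CO3 then brings the sequence back to the route at 7.

(b) Step 5, the Claisen–Schmidt condensation. The ketone is deactivated as its phenoxide and the aldehyde is electron-rich and ortho-substituted, so the reaction may stall or give chalcone/flavanone mixtures. The fallback sets out from 4 and keeps the same aldol bond construction with the phenol masked.
- NaH and chloromethyl methyl ether in DMF at 0 °C give 1-[3,4,6-trimethoxy-2-(methoxymethoxy)phenyl]ethanone F5.
- Condensation of F5 with 7 (KOH, EtOH, rt) passes through rac-3-[4-(benzyloxy)-2,3-dimethoxyphenyl]-3-hydroxy-1-[3,4,6-trimethoxy-2-(methoxymethoxy)phenyl]propan-1-one F6 (not isolated) and gives (E)-3-[4-(benzyloxy)-2,3-dimethoxyphenyl]-1-[3,4,6-trimethoxy-2-(methoxymethoxy)phenyl]prop-2-en-1-one F7.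
- 3 M HCl in MeOH at 50 °C removes the acetal and brings the sequence back at 9. Any flavanone 10 formed alongside is carried through step 6 unchanged in outcome.

(c) Step 7, selective 5-O-demethylation beside a benzyl ether. BCl3 may also cleave the benzyl ether, and the resulting boron phenolate could then attack the neighbouring 3'-OMe. The fallback sets out from 11 and swaps the benzyl group for one that is inert to BCl3.
- Hydrogenolysis first (H2, 10% Pd/C, EtOAc–THF) gives 2-(4-hydroxy-2,3-dimethoxyphenyl)-5,7,8-trimethoxy-4H-chromen-4-one F8.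
- Ac2O/pyridine converts it to 4-(5,7,8-trimethoxy-4-oxo-4H-chromen-2-yl)-2,3-dimethoxyphenyl acetate F9.
- BCl3 (CH2Cl2, −78 °C → 0 °C) now removes only the chelated 5-methyl group, giving 4-(5-hydroxy-7,8-dimethoxy-4-oxo-4H-chromen-2-yl)-2,3-dimethoxyphenyl acetate F10.
- K2CO3 in MeOH at rt cleaves the acetate and brings the sequence back at 13.

**Further compounds**
F1 | step 3 | 4-hydroxy-2,2-diphenyl-1,3-benzodioxole-5-carbaldehyde | O=Cc1ccc2OC(c3ccccc3)(c3ccccc3)Oc2c1O
F2 | step 3 | 4-methoxy-2,2-diphenyl-1,3-benzodioxole-5-carbaldehyde | COc1c(C=O)ccc2OC(c3ccccc3)(c3ccccc3)Oc12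
F3 | step 3 | 3,4-dihydroxy-2-methoxybenzaldehyde | COc1c(C=O)ccc(O)c1O
F4 | step 3 | 4-(benzyloxy)-3-hydroxy-2-methoxybenzaldehyde | COc1c(C=O)ccc(OCc2ccccc2)c1O
F5 | step 5 | 1-[3,4,6-trimethoxy-2-(methoxymethoxy)phenyl]ethanone | CC(=O)c1c(OC)cc(OC)c(OC)c1OCOC
F6 | step 5 | rac-3-[4-(benzyloxy)-2,3-dimethoxyphenyl]-3-hydroxy-1-[3,4,6-trimethoxy-2-(methoxymethoxy)phenyl]propan-1-one | COCOc1c(OC)c(OC)cc(OC)c1C(=O)CC(O)c1ccc(OCc2ccccc2)c(OC)c1OC
F7 | step 5 | (E)-3-[4-(benzyloxy)-2,3-dimethoxyphenyl]-1-[3,4,6-trimethoxy-2-(methoxymethoxy)phenyl]prop-2-en-1-one | COCOc1c(OC)c(OC)cc(OC)c1C(=O)/C=C/c1ccc(OCc2ccccc2)c(OC)c1OC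
F8 | step 7 | 2-(4-hydroxy-2,3-dimethoxyphenyl)-5,7,8-trimethoxy-4H-chromen-4-one | COc1cc(OC)c2c(=O)cc(-c3ccc(O)c(OC)c3OC)oc2c1OC
F9 | step 7 | 4-(5,7,8-trimethoxy-4-oxo-4H-chromen-2-yl)-2,3-dimethoxyphenyl acetate | COc1cc(OC)c2c(=O)cc(-c3ccc(OC(C)=O)c(OC)c3OC)oc2c1OC
F10 | step 7 | 4-(5-hydroxy-7,8-dimethoxy-4-oxo-4H-chromen-2-yl)-2,3-dimethoxyphenyl acetate | COc1cc(O)c2c(=O)cc(-c3ccc(OC(C)=O)c(OC)c3OC)oc2c1OC
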